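A direct plan would lithiate a protected ring A–B bibenzyl A1 between its two ring B oxygens, acylate it with an alkynyl Weinreb amide to the aryl ynone A2, build ring C by a Diels–Alder reaction of A2 with the silyloxydiene A3, and reduce the resulting benzophenone A4 to the bridging CH2, in about eighteen steps.
Its weakest steps would be:
(a) the cycloaddition that makes ring C, because it would be run on the most advanced intermediate with a fragile diene and its regiochemistry would rest on polarisation alone;
(b) the removal of the ketone oxygen, because a carbonyl between four ortho substituents would need phenol masking, hydride reduction and an acidic ionic hydrogenation, three late steps that add no skeleton;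
(c) the run-up, because a dozen olefination, reduction and reagent-making steps would precede the first ring-forming event.

**Plan of the new route**

Ring B (C1 chain to ring A, C3 OH, C4 bridging CH2, C5 OMe) is symmetric about its C1–C4 axis but for OH against OMe. It is therefore cut back to the symmetric dione 8, whose C2 is its only nucleophilic carbon.
Ring C (C1 bridge, C2 chain to ring D, C4 OH, C6 OMe) has the orsellinate pattern, so its bridge carbon and first chain carbon are bought as the ester and methyl carbons of 9.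
Cuts, in order: the ring B O–CH3 bond and aromatic unsaturation; the bridge CH2–C4 bond (three-component reductive alkylation); the dione ring (enone plus malonate); the CH2–CH2 bond of the ring C–D chain.
Rings A, C and D are bought; the ring B carbocycle is closed by Michael–Claisen annulation and becomes aromatic last.
No late cycloaddition and no diaryl ketone arise: the bridge carbon enters as an aldehyde and is reduced in the step that bonds it, and only two benzyl ethers are carried.

Key step: step 8

Remark: the target has no stereocentre; diones 8 and 19 are drawn as diketones although they exist largely as enols; compounds 1, 3, 5, 9, 12 and 17 are taken to be commercial.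

**Route**

Step 1
Reactants: 1 methyl 3-(4-hydroxy-3-methoxyphenyl)propanoate
Product: 2 3-(4-hydroxy-3-methoxyphenyl)propanal
Conditions: i-Bu2AlH (2.1 equiv), CH2Cl2, –78 °C; MeOH, then aq. potassium sodium tartrate
Reagents that add atoms: none
Why: Partial reduction of an ester, in which the first equivalent of hydride is spent on the phenol and the second gives a tetrahedral aluminium hemiacetal that is stable at –78 °C and releases the aldehyde only on work-up.

Step 2
Reactants: 2 3-(4-hydroxy-3-methoxyphenyl)propanal; 3 1-(triphenyl-λ5-phosphanylidene)propan-2-one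
Product: 4 (3E)-6-(4-hydroxy-3-methoxyphenyl)hex-3-en-2-one
Conditions: 3 (1.2 equiv), THF, reflux
Reagents that add atoms: none
Why: Wittig olefination with a ketone-stabilised ylide, which is too weakly basic to be quenched by the phenol and should give the E-enone.

Step 3
Reactants: 4 (3E)-6-(4-hydroxy-3-methoxyphenyl)hex-3-en-2-one; 5 diethyl propanedioate
Product: 8 5-[2-(4-hydroxy-3-methoxyphenyl)ethyl]cyclohexane-1,3-dione, via Michael adduct 6 (not isolated), via carbethoxy dione 7 (not isolated)
Conditions: NaOEt (2.2 equiv), EtOH, reflux; then aq. NaOH, reflux; then HCl to pH 1, reflux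
Reagents that add atoms: none
Why: Malonate adds to the enone β-carbon (Michael addition), the methyl ketone enolate closes the six-membered carbocycle of the future ring B on an ester carbonyl (intramolecular Claisen condensation, 6-exo-trig), and saponification with decarboxylation leaves the symmetric dione, which has no stereocentre, the phenoxide being a spectator.

Step 4
Reactants: 9 ethyl 2,4-dihydroxy-6-methylbenzoate (ethyl orsellinate)
Product: 11 ethyl 4-(benzyloxy)-2-methoxy-6-methylbenzoate, via monobenzyl ether 10 (not isolated)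
Conditions: BnBr (1.05 equiv), K2CO3, DMF, rt; then MeI (3 equiv), 50 °C
Reagents that add atoms: benzyl bromide, BrCc1ccccc1; iodomethane, CI
Why: Williamson etherification in two stages, the first para-selective because the 2-hydroxyl is held in a hydrogen bond to the ester carbonyl and is alkylated only by the excess of the small electrophile on warming.

Step 5
Reactants: 11 ethyl 4-(benzyloxy)-2-methoxy-6-methylbenzoate; 12 1-(benzyloxy)-3-(bromomethyl)benzene
Product: 14 ethyl 4-(benzyloxy)-2-{2-[3-(benzyloxy)phenyl]ethyl}-6-methoxybenzoate, via benzylic lithium species 13 (not isolated)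
Conditions: LiN(i-Pr)2 (1.15 equiv), THF, –78 °C; then 12 (0.95 equiv), –78 to –40 °C; aq. NH4Cl
Reagents that add atoms: none
Why: Lateral lithiation of an ortho-toluate gives a benzylic anion stabilised as an extended ester enolate, which the benzylic bromide alkylates in an SN2 reaction, the ring hydrogens between the oxygens being too weakly acidic for the amide base.

Step 6
Reactants: 14 ethyl 4-(benzyloxy)-2-{2-[3-(benzyloxy)phenyl]ethyl}-6-methoxybenzoate
Product: 15 (4-(benzyloxy)-2-{2-[3-(benzyloxy)phenyl]ethyl}-6-methoxyphenyl)methanol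
Conditions: LiAlH4 (1.5 equiv), THF, 0 °C to rt; Fieser work-up
Reagents that add atoms: none
Why: Hydride reduction of the hindered benzoate to the benzylic alcohol, to which the aryl benzyl and methyl ethers are inert.

Step 7
Reactants: 15 (4-(benzyloxy)-2-{2-[3-(benzyloxy)phenyl]ethyl}-6-methoxyphenyl)methanol
Product: 16 4-(benzyloxy)-2-{2-[3-(benzyloxy)phenyl]ethyl}-6-methoxybenzaldehyde
Conditions: activated MnO2 (10 equiv), CH2Cl2, rt
Reagents that add atoms: none
Why: Heterogeneous MnO2 oxidation of a benzylic alcohol stops at the aldehyde and needs no acid, which this electron-rich benzylic alcohol would not tolerate.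

Step 8
Reactants: 8 5-[2-(4-hydroxy-3-methoxyphenyl)ethyl]cyclohexane-1,3-dione; 16 4-(benzyloxy)-2-{2-[3-(benzyloxy)phenyl]ethyl}-6-methoxybenzaldehyde; 17 diethyl 2,6-dimethyl-1,4-dihydropyridine-3,5-dicarboxylate (Hantzsch ester)
Product: 19 2-[(4-(benzyloxy)-2-{2-[3-(benzyloxy)phenyl]ethyl}-6-methoxyphenyl)methyl]-5-[2-(4-hydroxy-3-methoxyphenyl)ethyl]cyclohexane-1,3-dione, via arylidene dione 18 (not isolated)
Conditions: 8 (1.0 equiv), 16 (1.0 equiv), 17 (1.1 equiv), proline (20 mol%), CH2Cl2/EtOH, rt to 40 °C
Reagents that add atoms: none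
Why: Proline condenses with aldehyde 16 to an iminium ion that the enol of 8 attacks at C2, and loss of proline gives the 2-arylidene-1,3-dione 18 (Knoevenagel condensation); this doubly activated alkene takes a hydride at its benzylic carbon from the 1,4-dihydropyridine 17, which becomes a pyridine, and protonation gives 19. The closest known reaction type is the organocatalytic three-component reductive alkylation of cyclic 1,3-diones with aryl aldehydes and Hantzsch esters (tandem Knoevenagel condensation and transfer hydrogenation). No ring is closed and no stereocentre is created, since 19 is largely enolic at C2 and the cis/trans relation of C2 and C5 is lost on aromatisation. The step needs site selectivity on the future ring B and mono-alkylation: C2 is the only carbon of 8 that can condense, so the bridge must end between the two oxygens, and addition of a second dione to 18 should be outrun by hydride transfer because 17 is present from the start and the two ortho substituents of ring C shield the benzylic carbon from a bulky dione but not from hydride. The position of the bridge on ring C needs no control, because its carbon is the former ester carbon of 9. The benzyl ethers, the free guaiacol hydroxyl and both saturated chains should be inert under these near-neutral conditions.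

Step 9
Reactants: 19 2-[(4-(benzyloxy)-2-{2-[3-(benzyloxy)phenyl]ethyl}-6-methoxyphenyl)methyl]-5-[2-(4-hydroxy-3-methoxyphenyl)ethyl]cyclohexane-1,3-dione
Product: 22 2-[(4-(benzyloxy)-2-{2-[3-(benzyloxy)phenyl]ethyl}-6-methoxyphenyl)methyl]-5-[2-(4-hydroxy-3-methoxyphenyl)ethyl]-3-methoxyphenol, via methyl enol ether 20 (not isolated), via iodo enone 21 (not isolated)
Conditions: I2 (2.2 equiv), MeOH, reflux; aq. Na2S2O3
Reagents that add atoms: methanol, CO
Why: Iodine–methanol oxidative aromatisation, in which HI formed in the flask turns the dione into its methyl enol ether (a single compound because the two carbonyls of 19 are equivalent), iodination next to the remaining carbonyl and loss of HI give a cyclohexadienone that tautomerises to the phenol, so one oxygen ends as OMe and the other as OH with the bridge between them, while the accumulating HI should keep the electron-rich rings from being iodinated.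

Step 10
Reactants: 22 2-[(4-(benzyloxy)-2-{2-[3-(benzyloxy)phenyl]ethyl}-6-methoxyphenyl)methyl]-5-[2-(4-hydroxy-3-methoxyphenyl)ethyl]-3-methoxyphenol
Product: 23 2-{[4-hydroxy-2-[2-(3-hydroxyphenyl)ethyl]-6-methoxyphenyl]methyl}-5-[2-(4-hydroxy-3-methoxyphenyl)ethyl]-3-methoxyphenol (target, CNP0078999.0)
Conditions: H2 (1 atm), 10% Pd/C, EtOAc/MeOH, rt
Reagents that add atoms: none
Why: Palladium-catalysed hydrogenolysis cleaves the two aryl benzyl ethers and should leave the methyl ethers, the phenols and the diarylmethane untouched.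

**Compound list**

1 | methyl 3-(4-hydroxy-3-methoxyphenyl)propanoate | COC(=O)CCc1ccc(O)c(OC)c1 | starting material
2 | 3-(4-hydroxy-3-methoxyphenyl)propanal | O=CCCc1ccc(O)c(OC)c1 | intermediate
3 | 1-(triphenyl-λ5-phosphanylidene)propan-2-one | CC(=O)C=P(c1ccccc1)(c1ccccc1)c1ccccc1 | starting material
4 | (3E)-6-(4-hydroxy-3-methoxyphenyl)hex-3-en-2-one | CC(=O)/C=C/CCc1ccc(O)c(OC)c1 | intermediate
5 | diethyl propanedioate | CCOC(=O)CC(=O)OCC | starting material
6 | diethyl 2-[1-(4-hydroxy-3-methoxyphenyl)-5-oxohexan-3-yl]propanedioate, racemic (not isolated) | CCOC(=O)C(C(=O)OCC)C(CCc1ccc(O)c(OC)c1)CC(C)=O | intermediate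
7 | ethyl 6-[2-(4-hydroxy-3-methoxyphenyl)ethyl]-2,4-dioxocyclohexane-1-carboxylate, racemic (not isolated) | CCOC(=O)C1C(=O)CC(=O)CC1CCc1ccc(O)c(OC)c1 | intermediate
8 | 5-[2-(4-hydroxy-3-methoxyphenyl)ethyl]cyclohexane-1,3-dione | O=C1CC(=O)CC(CCc2ccc(O)c(OC)c2)C1 | intermediate
9 | ethyl 2,4-dihydroxy-6-methylbenzoate | CCOC(=O)c1c(C)cc(O)cc1O | starting material
10 | ethyl 4-(benzyloxy)-2-hydroxy-6-methylbenzoate (not isolated) | CCOC(=O)c1c(C)cc(OCc2ccccc2)cc1O | intermediate
11 | ethyl 4-(benzyloxy)-2-methoxy-6-methylbenzoate | CCOC(=O)c1c(C)cc(OCc2ccccc2)cc1OC | intermediate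
12 | 1-(benzyloxy)-3-(bromomethyl)benzene | BrCc1cccc(OCc2ccccc2)c1 | starting material
13 | {[5-(benzyloxy)-2-(ethoxycarbonyl)-3-methoxyphenyl]methyl}lithium (not isolated) | [Li]Cc1cc(OCc2ccccc2)cc(OC)c1C(=O)OCC | intermediate
14 | ethyl 4-(benzyloxy)-2-{2-[3-(benzyloxy)phenyl]ethyl}-6-methoxybenzoate | CCOC(=O)c1c(CCc2cccc(OCc3ccccc3)c2)cc(OCc2ccccc2)cc1OC | intermediate
15 | (4-(benzyloxy)-2-{2-[3-(benzyloxy)phenyl]ethyl}-6-methoxyphenyl)methanol | OCc1c(CCc2cccc(OCc3ccccc3)c2)cc(OCc2ccccc2)cc1OC | intermediate
16 | 4-(benzyloxy)-2-{2-[3-(benzyloxy)phenyl]ethyl}-6-methoxybenzaldehyde | O=Cc1c(CCc2cccc(OCc3ccccc3)c2)cc(OCc2ccccc2)cc1OC | intermediate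
17 | diethyl 2,6-dimethyl-1,4-dihydropyridine-3,5-dicarboxylate | CCOC(=O)C1=C(C)NC(C)=C(C(=O)OCC)C1 | starting material
18 | 2-[(4-(benzyloxy)-2-{2-[3-(benzyloxy)phenyl]ethyl}-6-methoxyphenyl)methylidene]-5-[2-(4-hydroxy-3-methoxyphenyl)ethyl]cyclohexane-1,3-dione (not isolated) | O=C1CC(CCc2ccc(O)c(OC)c2)CC(=O)C1=Cc1c(CCc2cccc(OCc3ccccc3)c2)cc(OCc2ccccc2)cc1OC | intermediate
19 | 2-[(4-(benzyloxy)-2-{2-[3-(benzyloxy)phenyl]ethyl}-6-methoxyphenyl)methyl]-5-[2-(4-hydroxy-3-methoxyphenyl)ethyl]cyclohexane-1,3-dione | O=C1CC(CCc2ccc(O)c(OC)c2)CC(=O)C1Cc1c(CCc2cccc(OCc3ccccc3)c2)cc(OCc2ccccc2)cc1OC | intermediate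
20 | 2-[(4-(benzyloxy)-2-{2-[3-(benzyloxy)phenyl]ethyl}-6-methoxyphenyl)methyl]-5-[2-(4-hydroxy-3-methoxyphenyl)ethyl]-3-methoxycyclohex-2-en-1-one, racemic (not isolated) | COC1=C(Cc2c(CCc3cccc(OCc4ccccc4)c3)cc(OCc3ccccc3)cc2OC)C(=O)CC(CCc2ccc(O)c(OC)c2)C1 | intermediate
21 | 2-[(4-(benzyloxy)-2-{2-[3-(benzyloxy)phenyl]ethyl}-6-methoxyphenyl)methyl]-5-[2-(4-hydroxy-3-methoxyphenyl)ethyl]-6-iodo-3-methoxycyclohex-2-en-1-one, diastereomer mixture (not isolated) | COC1=C(Cc2c(CCc3cccc(OCc4ccccc4)c3)cc(OCc3ccccc3)cc2OC)C(=O)C(I)C(CCc2ccc(O)c(OC)c2)C1 | intermediate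
22 | 2-[(4-(benzyloxy)-2-{2-[3-(benzyloxy)phenyl]ethyl}-6-methoxyphenyl)methyl]-5-[2-(4-hydroxy-3-methoxyphenyl)ethyl]-3-methoxyphenol | COc1cc(CCc2cc(O)c(Cc3c(CCc4cccc(OCc5ccccc5)c4)cc(OCc4ccccc4)cc3OC)c(OC)c2)ccc1O | intermediate
23 | 2-{[4-hydroxy-2-[2-(3-hydroxyphenyl)ethyl]-6-methoxyphenyl]methyl}-5-[2-(4-hydroxy-3-methoxyphenyl)ethyl]-3-methoxyphenol | COc1cc(CCc2cc(O)c(Cc3c(CCc4cccc(O)c4)cc(O)cc3OC)c(OC)c2)ccc1O | target

**Count and risks**

Total step count: 10. Longest linear sequence: 7 steps (steps 4 to 10, from ethyl orsellinate 9); the ring A branch (steps 1 to 3) joins at step 8.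

Steps most likely to fail:

Step 9 (aromatisation). The enol ether may be methylated a second time to the ring B dimethyl ether, the acid formed may split the electron-rich ring C benzyl group from C2 of the dione, or the phenolic rings may be iodinated. The fallback sets out from 19 and comes back at 22. The dione would be converted into its methyl enol ether 20 with HC(OMe)3 and catalytic TsOH in MeOH and isolated. LiN(i-Pr)2 (2.2 equiv) and Me3SiCl in THF at –78 °C would then give the doubly silylated dienol ether {[6-({4-(benzyloxy)-2-[2-(3-(benzyloxy)phenyl)ethyl]-6-methoxyphenyl}methyl)-5-methoxy-3-{2-[3-methoxy-4-(trimethylsilyloxy)phenyl]ethyl}cyclohexa-1,5-dien-1-yl]oxy}trimethylsilane F1. Saegusa–Ito dehydrogenation with Pd(OAc)2 (divalent palladium) in MeCN, tautomerisation of the dienone and cleavage of the aryl silyl ether with K2CO3 in MeOH on work-up would give 22 without acid or electrophilic halogen.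

Step 8 (three-component union). Condensation of the hindered, electron-rich aldehyde may be slow, or a second dione may add to the arylidene intermediate before hydride transfer. The fallback sets out from 15 and 8 and comes back at 19. The benzylic alcohol 15, which ionises readily to a 2,4-dialkoxybenzyl cation, would alkylate the enol of 8 (used in excess) at C2 in (CF3)2CHOH with catalytic TsOH at room temperature. This dehydrative SN1 alkylation needs neither the aldehyde nor a reductant and makes no new compound (F0).

Step 5 (lateral alkylation). The benzylic anion may condense with the ester group of unreacted 11, or the product may be alkylated a second time. The fallback sets out from 11 and comes back at 15. Saponification (KOH, aq. DMSO, 100 °C) would give 4-(benzyloxy)-2-methoxy-6-methylbenzoic acid F2. Its dianion (LiN(i-Pr)2, 2.2 equiv, THF, –78 to 0 °C) cannot be acylated by its own carboxylate and would be alkylated by 12 to 4-(benzyloxy)-2-{2-[3-(benzyloxy)phenyl]ethyl}-6-methoxybenzoic acid F3. LiAlH4 in THF would reduce F3 to 15.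

**Further compounds**

F1 | step 9 | {[6-({4-(benzyloxy)-2-[2-(3-(benzyloxy)phenyl)ethyl]-6-methoxyphenyl}methyl)-5-methoxy-3-{2-[3-methoxy-4-(trimethylsilyloxy)phenyl]ethyl}cyclohexa-1,5-dien-1-yl]oxy}trimethylsilane, racemic | COC1=C(Cc2c(CCc3cccc(OCc4ccccc4)c3)cc(OCc3ccccc3)cc2OC)C(O[Si](C)(C)C)=CC(CCc2ccc(O[Si](C)(C)C)c(OC)c2)C1
F0 | step 8 | none | none
F2 | step 5 | 4-(benzyloxy)-2-methoxy-6-methylbenzoic acid | Cc1cc(OCc2ccccc2)cc(OC)c1C(=O)O
F3 | step 5 | 4-(benzyloxy)-2-{2-[3-(benzyloxy)phenyl]ethyl}-6-methoxybenzoic acid | OC(=O)c1c(CCc2cccc(OCc3ccccc3)c2)cc(OCc2ccccc2)cc1OC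
A1 | direct plan | 1-(benzyloxy)-2-methoxy-4-{2-[3-methoxy-5-(methoxymethoxy)phenyl]ethyl}benzene | COCOc1cc(CCc2ccc(OCc3ccccc3)c(OC)c2)cc(OC)c1
A2 | direct plan | 1-{4-[2-(4-(benzyloxy)-3-methoxyphenyl)ethyl]-2-methoxy-6-(methoxymethoxy)phenyl}-5-[3-(benzyloxy)phenyl]pent-2-yn-1-one | COCOc1cc(CCc2ccc(OCc3ccccc3)c(OC)c2)cc(OC)c1C(=O)C#CCCc1cccc(OCc2ccccc2)c1
A3 | direct plan | 1,1-dimethoxy-3-(trimethylsilyloxy)buta-1,3-diene | COC(OC)=CC(=C)O[Si](C)(C)C
A4 | direct plan | {4-[2-(4-(benzyloxy)-3-methoxyphenyl)ethyl]-2-methoxy-6-(methoxymethoxy)phenyl}{2-[2-(3-(benzyloxy)phenyl)ethyl]-4-hydroxy-6-methoxyphenyl}methanone | COCOc1cc(CCc2ccc(OCc3ccccc3)c(OC)c2)cc(OC)c1C(=O)c1c(CCc2cccc(OCc3ccccc3)c2)cc(O)cc1OC
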